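Ring carbons are numbered C1 (quaternary oxirane carbon bearing the benzoyloxymethyl carbon C7), C2 (benzoate), C3 (carbinol), C4=C5 and C6 (oxirane CH). On this cyclohexene ring, O3 and O6 lie on one face across C4=C5 and C1–C2 is an oxygenated two-carbon unit, the imprint of a [4+2] adduct of an (E,E)-1,4-dioxygenated butadiene and an oxygenated enal. One catalytic asymmetric Diels–Alder reaction forms C1–C6 and C2–C3, closes the carbocycle and sets all four ring stereocentres. Its partners are commercial (E,E)-1,4-diacetoxybutadiene and the (Z)-enol benzoate of bromomalonaldehyde; the bromine is later displaced by O6 with inversion at C1.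

Key step: step 2

Remark (assumption): the catalyst antipode must leave open the Si face of the bromine-bearing carbon of 3; by analogy with 2-bromoacrolein this is assigned to the (R)-series, and the (S)-series would be used instead should the analogy be reversed for this β-acyloxy enal; locants in the names of 5–8 follow the target numbering given above.

Step 1
Reactants: 1 bromomalonaldehyde (reacting as its enol); 2 benzoyl chloride
Product: 3 (Z)-3-(benzoyloxy)-2-bromoprop-2-enal (benzoyloxy cis to Br, trans to CHO)
Conditions: Et3N (1.05 equiv), CH2Cl2, −20 → 0 °C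
Reagents that add atoms: benzoyl chloride (= 2), O=C(Cl)c1ccccc1
Why: O-acylation of a strongly acidic enol (a vinylogous carboxylic acid) by an acid chloride under amine base gives the enol benzoate; the delocalised enolate should react from its extended form, which places the benzoyloxy group anti to the formyl group across C=C, the (Z)-isomer because Br outranks CHO, and this is also expected to be the more stable geometry.

Step 2
Reactants: 3 (Z)-3-(benzoyloxy)-2-bromoprop-2-enal; 4 (1E,3E)-buta-1,3-diene-1,4-diyl diacetate
Product: 5 (1R,2S,3R,6S)-3,6-diacetoxy-2-(benzoyloxy)-1-bromocyclohex-4-ene-1-carbaldehyde (Br and the C2 benzoate on one face; CHO and both acetoxy groups on the other)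
Conditions: (R)-tetrahydro-1-(2-methylphenyl)-3,3-diphenyl-1H,3H-pyrrolo[1,2-c][1,3,2]oxazaborole (C24H24BNO, 20 mol%) + HN(SO2CF3)2 (17 mol%), CH2Cl2, −78 → −20 °C; 4 (2 equiv)
Reagents that add atoms: none
Why: The N-protonated oxazaborolidine binds the formyl oxygen of 3 (supported by a formyl C–H···O contact to the ring oxygen), lowers its LUMO and screens one enantioface, and s-cis diene 4 then adds in a concerted, asynchronous suprafacial [4+2] cycloaddition that forms C1–C6 and C2–C3 together. The closest known reaction type is the oxazaborolidinium-catalysed Diels–Alder reaction of 2-bromoacrolein and other α-substituted enals with acyclic oxygenated dienes. The cyclohexene ring, the only ring formed, is closed by intermolecular [4πs+2πs] annulation in which both σ-bonds arise in one step. C3 and C6 become cis because the (E,E)-diene adds suprafacially, C2 keeps its benzoate cis to the C1 bromine because the (Z)-geometry of 3 is retained, the C1/C6 relationship (Br anti to the C6 acetoxy group) follows from the formyl group lying endo, and the absolute configuration comes from the catalyst, which is expected to leave the Si face of the bromine-bearing carbon open. The step needs endo-formyl and enantiofacial selectivity: the first should be favoured by secondary overlap of the boron-bound formyl group with the diene and by Br and the benzoyloxy group (cis to each other) both taking the roomier exo side, the second by the rigid catalyst–aldehyde complex, while the twofold-symmetric diene leaves no regiochemical choice.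

Step 3
Reactants: 5 (1R,2S,3R,6S)-3,6-diacetoxy-2-(benzoyloxy)-1-bromocyclohex-4-ene-1-carbaldehyde
Product: 6 (1R,2S,3R,6S)-3,6-diacetoxy-2-(benzoyloxy)-1-bromo-1-(hydroxymethyl)cyclohex-4-ene
Conditions: NaBH4 (1 equiv), THF/MeOH (4:1), −78 °C; pH 7 phosphate buffer quench at −78 °C
Reagents that add atoms: none
Why: Borohydride reduction of an aldehyde: the α-bromo, α-quaternary formyl group is highly electrophilic and should be reduced within minutes at −78 °C, where the esters, the tertiary bromide and the alkene are inert and the alkoxyborate, quenched cold, has no chance to displace bromide or accept an acetyl group; no stereocentre is created.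

Step 4
Reactants: 6 (1R,2S,3R,6S)-3,6-diacetoxy-2-(benzoyloxy)-1-bromo-1-(hydroxymethyl)cyclohex-4-ene; 2 benzoyl chloride
Product: 7 (1R,2S,3R,6S)-3,6-diacetoxy-2-(benzoyloxy)-1-[(benzoyloxy)methyl]-1-bromocyclohex-4-ene
Conditions: pyridine, 4-(dimethylamino)pyridine (cat.), CH2Cl2, 0 °C → rt
Reagents that add atoms: benzoyl chloride (= 2), O=C(Cl)c1ccccc1
Why: Pyridine/4-(dimethylamino)pyridine-mediated acylation (nucleophilic catalysis) of the only free hydroxyl group; no selectivity question arises because O3 and O6 are still acetylated.

Step 5
Reactants: 7 (1R,2S,3R,6S)-3,6-diacetoxy-2-(benzoyloxy)-1-[(benzoyloxy)methyl]-1-bromocyclohex-4-ene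
Product: 8 (1R,2S,3R,6S)-2-(benzoyloxy)-1-[(benzoyloxy)methyl]-1-bromocyclohex-4-ene-3,6-diol
Conditions: HCl (0.5 mol/L) in MeOH/CH2Cl2 (3:1), 0 °C → rt
Reagents that add atoms: none
Why: Acid-catalysed transesterification with methanol removes aliphatic acetates much faster than the conjugated, bulkier benzoates; the tertiary bromide and the allylic C–O bonds, deactivated toward ionisation by the neighbouring oxygen and bromine substituents, are expected to survive, and the acidic medium avoids premature oxirane formation and base-type acyl migration.

Step 6
Reactants: 8 (1R,2S,3R,6S)-2-(benzoyloxy)-1-[(benzoyloxy)methyl]-1-bromocyclohex-4-ene-3,6-diol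
Product: 9 [(1S,2S,3R,6S)-2-(benzoyloxy)-3-hydroxy-7-oxabicyclo[4.1.0]hept-4-en-1-yl]methyl benzoate (the target)
Conditions: 1,8-diazabicyclo[5.4.0]undec-7-ene (DBU, 1.1 equiv), CH2Cl2, 0 °C; pH 7 buffer quench
Reagents that add atoms: none
Why: Intramolecular Williamson etherification (halohydrin-to-epoxide closure, 3-exo-tet): in the half-chair with Br axial and CH2OBz equatorial, the pseudoaxial C6 oxygen is antiperiplanar to C1–Br and should displace bromide with inversion at C1, placing the oxirane oxygen cis to O3 and C7 on the opposite face as in the target while C2, C3 and C6 stay untouched; at 0 °C with only a slight excess of the amidine, benzoyl migration and E2 loss of HBr should stay minor.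

Compound list
1 | bromomalonaldehyde (2-bromopropanedial, present as its enol) | O=CC(Br)C=O | starting material
2 | benzoyl chloride | O=C(Cl)c1ccccc1 | starting material
3 | (Z)-3-(benzoyloxy)-2-bromoprop-2-enal | O=C/C(Br)=C/OC(=O)c1ccccc1 | intermediate
4 | (1E,3E)-buta-1,3-diene-1,4-diyl diacetate | CC(=O)O/C=C/C=C/OC(C)=O | starting material
5 | (1R,2S,3R,6S)-3,6-diacetoxy-2-(benzoyloxy)-1-bromocyclohex-4-ene-1-carbaldehyde | O=C[C@]1(Br)[C@@H](OC(=O)c2ccccc2)[C@H](OC(C)=O)C=C[C@@H]1OC(C)=O | intermediate
6 | (1R,2S,3R,6S)-3,6-diacetoxy-2-(benzoyloxy)-1-bromo-1-(hydroxymethyl)cyclohex-4-ene | OC[C@]1(Br)[C@@H](OC(=O)c2ccccc2)[C@H](OC(C)=O)C=C[C@@H]1OC(C)=O | intermediate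
7 | (1R,2S,3R,6S)-3,6-diacetoxy-2-(benzoyloxy)-1-[(benzoyloxy)methyl]-1-bromocyclohex-4-ene | O=C(OC[C@]1(Br)[C@@H](OC(=O)c2ccccc2)[C@H](OC(C)=O)C=C[C@@H]1OC(C)=O)c1ccccc1 | intermediate
8 | (1R,2S,3R,6S)-2-(benzoyloxy)-1-[(benzoyloxy)methyl]-1-bromocyclohex-4-ene-3,6-diol | O=C(OC[C@]1(Br)[C@@H](OC(=O)c2ccccc2)[C@H](O)C=C[C@@H]1O)c1ccccc1 | intermediate
9 | [(1S,2S,3R,6S)-2-(benzoyloxy)-3-hydroxy-7-oxabicyclo[4.1.0]hept-4-en-1-yl]methyl benzoate | O=C(OC[C@]12O[C@H]1C=C[C@@H](O)[C@@H]2OC(=O)c1ccccc1)c1ccccc1 | target

Total step count: 6. Longest linear sequence: 6 steps (1 → 3 → 5 → 6 → 7 → 8 → 9); the diene 4 is purchased.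

Steps most likely to fail

First, step 2 (the cycloaddition). A weakly nucleophilic bis-enol-ester diene meets an enal tempered by its β-acyloxy group. The reaction may be too slow at temperatures where the catalyst controls the face, so that conversion, endo preference or enantioselectivity falls short, or the Lewis acid may strip the enol benzoate. The fallback moves absolute control from catalysis to resolution. Setting out from 3 and 4, the cycloaddition is run without chiral information (BF3·OEt2, CH2Cl2, −40 °C, or heating in toluene). This should give the endo-formyl adduct as a racemate, that is 5 together with its mirror image, the (1S,2R,3S,6R)-bromo aldehyde ent-5 (F1). The mixture of 5 and F1 is carried through the borohydride reduction of the main route, giving 6 together with the mirror-image bromo alcohol ent-6 (F2). The benzoylation of the main route then converts 6 and F2 into 7 together with the mirror-image dibenzoate ent-7 (F3). Preparative HPLC on cellulose tris(3,5-dimethylphenylcarbamate) separates F3 from its antipode; the (1R,2S,3R,6S) enantiomer is 7, where the route is rejoined.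

Second, step 6 (the oxirane closure). Under base a benzoyl group may shift from O2 to the free O3 (or from O7 to O6) in competition with ring closure, and the O2/O3 shift may continue in the product. The fallback masks O3 for the closure and releases it under acid. Setting out from 8, the less hindered C3 hydroxyl (the C6 hydroxyl sits next to the quaternary C1) is silylated with Et3SiCl/imidazole in CH2Cl2 at −20 °C to give the 3-O-triethylsilyl ether of 8 (F4). DBU in CH2Cl2 at 0 °C then closes the oxirane of F4 to the 3-O-triethylsilyl ether of 9 (F5), in which no hydroxyl is left to accept a benzoyl group. HF·pyridine buffered with excess pyridine in THF at 0 °C removes the silyl group of F5 under conditions that should not move esters, and gives 9, where the route is rejoined.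

Third, step 5 (the deacetylation). Methanolysis of the C6 acetate, flanked by the quaternary C1, may be too slow, and forcing the acid may begin to remove or shift benzoates. The fallback replaces chemical discrimination by enzymatic hydrolysis. Setting out from 7, Candida antarctica lipase B (immobilised) in pH 7 phosphate buffer/tert-butyl methyl ether at 30 °C should hydrolyse the two acetates, while the aryl esters, poor substrates for this enzyme, remain. The product is 8 itself, where the route is rejoined, so no new compound is made (F0).

Further compounds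
F1 | step 2 | ent-5, (1S,2R,3S,6R)-3,6-diacetoxy-2-(benzoyloxy)-1-bromocyclohex-4-ene-1-carbaldehyde | O=C[C@@]1(Br)[C@H](OC(=O)c2ccccc2)[C@@H](OC(C)=O)C=C[C@H]1OC(C)=O
F2 | step 2 | ent-6, (1S,2R,3S,6R)-3,6-diacetoxy-2-(benzoyloxy)-1-bromo-1-(hydroxymethyl)cyclohex-4-ene | OC[C@@]1(Br)[C@H](OC(=O)c2ccccc2)[C@@H](OC(C)=O)C=C[C@H]1OC(C)=O
F3 | step 2 | ent-7, (1S,2R,3S,6R)-3,6-diacetoxy-2-(benzoyloxy)-1-[(benzoyloxy)methyl]-1-bromocyclohex-4-ene | O=C(OC[C@@]1(Br)[C@H](OC(=O)c2ccccc2)[C@@H](OC(C)=O)C=C[C@H]1OC(C)=O)c1ccccc1
F4 | step 6 | 3-O-triethylsilyl ether of 8 | O=C(OC[C@]1(Br)[C@@H](OC(=O)c2ccccc2)[C@H](O[Si](CC)(CC)CC)C=C[C@@H]1O)c1ccccc1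
F5 | step 6 | 3-O-triethylsilyl ether of 9 | O=C(OC[C@]12O[C@H]1C=C[C@@H](O[Si](CC)(CC)CC)[C@@H]2OC(=O)c1ccccc1)c1ccccc1
F0 | step 5 | none | none
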